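The constants of the next run are the loading, 0.01 mol% of enzyme on substrate, and the time, 15 h. The charge of substrate is mine to choose, and I must decide whether one flask at the top of the range will do or whether the full row has to be run.

in all of them: enzyme 0.01 mol%
- west: substrate 28 mM; run made earlier
- south: substrate 120 mM; run made earlier
- Sunday's: substrate 20 mM; time 15 h
- Friday's: substrate 30 mM; time 15 h
- Saturday's: substrate 50 mM; time 15 h
- Monday's: substrate 80 mM; time 15 h
- Tuesday's: substrate 100 mM; time 15 h

- west (time / h: target / %, substrate / %): 3.00: 14, 82; 6.00: 23, 76; 10.0: 30, 71; 12.0: 33, 70; 15.0: 39, 64
- south (time / h: target / %, substrate / %): 3.00: 16, 78; 6.00: 26, 73; 10.0: 36, 63; 12.0: 41, 59; 15.0: 46, 52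

(readings scatter by 2 percentage points)

- amount of target at the end, in percent of the substrate charged for Sunday's, Friday's, Saturday's, Monday's, Tuesday's, in this order
- the course of these numbers from the first flask to the last (hardly changes / falls, then rises / rises all the way / rises, then falls / falls all the way)

- "hardly changes" means that all values lie within two and a half points (for a concentration: within two and a half percent of the largest)

1. I start from the balance of the smaller charge. Enzyme stands at one to 10000 substrate and, as a catalyst, comes back after each round, so I count target per enzyme.

2. West ends at 39 %, which makes 3900 target per enzyme. I call this N, the turnover number: percent of target divided by the loading, per enzyme charged. South gives 4600.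

3. South holds 4.29 times the charge of west, but its N is 1.18 times west's. Their gap is 7 percentage points, with a scatter of 2 points on each reading.

4. My own reckoning is a straight line in N between the two charges. It gives 4070 for Saturday's and 4450 for Tuesday's. That is a gap of just 3.8 points in target, and a line through two ends shows no bend between them.

5. The forecast reads 36 %, 40 %, 43 %, 45 %, 46 %, shape rises all the way: “a gentle rise, flattening out”. At Saturday's and Tuesday's it stands above my line.

6. So I don't charge Tuesday's by itself; I run the full row, from 20 mM to 100 mM.

The row comes out at 25.4 %, 39.2 %, 51.8 %, 53.7 %, 50.9 %: rises, then falls.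

    substrate + enzyme → target + enzyme, rate k1*[substrate]^3*[enzyme]/(1 + ([substrate]/Kh1)^3) (27.0 mM, k = 35000 M⁻³ s⁻¹)
    2 enzyme ⇌ resting dimer (K = 3.90 × 10⁶ M⁻¹, k = 1.40 × 10⁵ M⁻¹ h⁻¹)

The row turns at 68 mM. In Tuesday's flask, after 4.50 h, 88.2 % of the catalyst is resting dimer, the resting state, and 11.8 % is enzyme. Put into N, Sunday's flask gives 2540, below the 3900 read for west. Monday's flask gives 5370, above the 4600 read for south, and Tuesday's flask, with a larger charge than Monday's, gives 5090.

The runs come from a simulation with made-up constants; scatter was added.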